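Target and intermediate B I took together as a pool, because at 2.5 min the winter and autumn runs, with different charges of capture agent, divided it alike: the split, target as a fraction of the pool at a given time, read 0.568 over the two runs together.

all flasks: substrate 10 mM
- winter: capture agent 0.50 mM; run made earlier
- autumn: capture agent 0.75 mM; run made earlier
- flask: capture agent 1.00 mM; time 2.5 min

| run | time / min | target / % | intermediate B / % |
|---|---|---|---|
| winter | 0.200 | 0 | 0.8 |
| winter | 0.500 | 1.1 | 2.6 |
| winter | 1.00 | 4.6 | 6.8 |
| winter | 2.50 | 21.7 | 16.4 |
| autumn | 0.667 | 1.2 | 4.1 |
| autumn | 1.33 | 7.3 | 9.9 |
| autumn | 2.00 | 14.4 | 14.2 |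
| autumn | 2.50 | 21.3 | 16.3 |

(standard deviation of a reading: 0.3 percentage points)

1. amount of target in the flask at 2.5 min, in percent of the substrate charged
2. amount of intermediate B in the flask at 2.5 min, in percent of the substrate charged
3. amount of decomposed reagent in the flask at 2.5 min, in percent of the substrate charged

- the numbers in the tables scatter by 0.3 percentage points (one standard deviation)
- candidate steps: substrate -> intermediate A; intermediate A -> intermediate B; intermediate B <-> target; intermediate A + capture agent -> trapped intermediate; intermediate A -> decomposed reagent

The pool at 2.5 min read 38.1% of the charge in the winter run and 37.6% in the autumn run, a step of 0.5 percentage points against a scatter of 0.3 points per reading. I took that step once more for the flask, which gave a pool of 37.1%, and the split then gave me target 21.1% and intermediate B 16.0%; it told me nothing of decomposed reagent, which no run read.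

The forecast, finding that going from the winter to the autumn charge of capture agent “does nothing measurable”, gave target 21.3% (20% to 22.2%), intermediate B 16.3% (15.4% to 17%) and decomposed reagent 4% (0% to 15%), higher than my figures for target and for intermediate B.

The flask gave target 20.5%, intermediate B 15.7% and decomposed reagent 6.48%, each inside the range of the forecast.

    substrate → intermediate A (k = 0.0140 s⁻¹)
    intermediate A → intermediate B (k = 0.00670 s⁻¹)
    intermediate B ⇌ target (K = 2.40, k = 0.0270 s⁻¹)
    intermediate A + capture agent → trapped intermediate (k = 2.20 L mol⁻¹ s⁻¹)
    intermediate A → decomposed reagent (k = 0.00120 s⁻¹)

The split in the flask came to 0.566 against the 0.568 I had carried, on a pool of 36.2% where I had reckoned 37.1%. The nearest charge of capture agent above this one that moved target by 5 points, the substrate and the time held, was 5.53 mM. For the same flask read at 1.0 min, the winter split at that time, 0.404, set on its pool of 10.6%, gave target 4.29%, and that flask held 3.83%.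

The readings are calculated on assumed constants.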